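**Retrosynthetic overview**

1. Target 16 ← tetraphenol 15 (Br2) ← tetra(methyl ether) 13 (BBr3). The last four bromines go ortho to the phenols on the aryl rings at pyrrole C3 and C4; the aroyl rings arrive already brominated.
2. 13 ← bis-ynone 8 + two molecules of pyrone 11. Each aroyl benzene ring reads C1 (ketone-bearing), C2–H, C3–Br, C4–OMe, C5–Br, C6–H. It is cut at C1–C6 and C2–C3, so aryl C3–C6 are pyrone C3–C6 and aryl C1, C2 are the two alkyne carbons of a terminal ynone; CO2 is lost.
3. 8 ← bis(Weinreb amide) 5 + ethynylmagnesium bromide 6; 5 ← diacid 3 ← two molecules of 4-methoxyphenylpyruvic acid 1 + NH3 (oxidative dimerisation, Paal–Knorr).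
4. 11 ← 4-methoxy-2-pyrone 10 ← 4-hydroxy-2H-pyran-2-one 9 (O-methylation, dibromination).
5. Ring order: pyrrole ring (step 1), then both aroyl benzene rings together (step 6); the two anisyl rings come from 1.

Key step: step 6

Assumption: 4-hydroxy-2H-pyran-2-one 9 is taken as a catalogue compound; intermediates 2, 7 and 12 form as stereoisomer mixtures whose stereocentres are destroyed in the same step, so they are drawn without configuration.

**Route**

Step 1
Reactants: 1 4-methoxyphenylpyruvic acid (2 molecules per product)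
Product: 3 3,4-bis(4-methoxyphenyl)-1H-pyrrole-2,5-dicarboxylic acid, via dilithium 3,4-bis(4-methoxyphenyl)-2,5-dioxohexanedioate 2 (not isolated)
Conditions: n-BuLi (2 equiv per acid), THF, −78 °C; I2 (0.5 equiv per acid), −78 °C → rt; NH3 (7 M in MeOH, excess), rt; aq HCl work-up
Reagents that add atoms: ammonia N; n-butyllithium [Li]CCCC (lithium of intermediate 2 only)
Why: Double deprotonation of 1 (largely enolic) gives the carboxylate enolate, iodine joins two of them at the benzylic carbon (oxidative enolate dimerisation) to the 1,4-diketone 2, and Paal–Knorr condensation of its two electrophilic alpha-keto acid carbonyls with ammonia should close the pyrrole.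

Step 2
Reactants: 3 3,4-bis(4-methoxyphenyl)-1H-pyrrole-2,5-dicarboxylic acid
Product: 5 N2,N5-dimethoxy-N2,N5-dimethyl-3,4-bis(4-methoxyphenyl)-1H-pyrrole-2,5-dicarboxamide, via 2,5-bis(imidazol-1-ylcarbonyl)-3,4-bis(4-methoxyphenyl)-1H-pyrrole 4 (not isolated)
Conditions: CDI (2.4 equiv), DMF, rt → 40 °C; MeNHOMe·HCl (3 equiv), rt
Reagents that add atoms: 1,1'-carbonyldiimidazole O=C(n1ccnc1)n1ccnc1 (imidazole units of intermediate 4 only); N,O-dimethylhydroxylamine hydrochloride CNOC.Cl
Why: Activation as the acyl imidazole and aminolysis by the hydroxylamine is a standard Weinreb amide synthesis under near-neutral conditions, which avoids base-induced loss of HCl from an N–H pyrrole acid chloride.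

Step 3
Reactants: 5 N2,N5-dimethoxy-N2,N5-dimethyl-3,4-bis(4-methoxyphenyl)-1H-pyrrole-2,5-dicarboxamide; 6 ethynylmagnesium bromide
Product: 8 1,1'-[3,4-bis(4-methoxyphenyl)-1H-pyrrole-2,5-diyl]bis(prop-2-yn-1-one), via tris(bromomagnesium) bis(hemiaminal) adduct 7 (not isolated)
Conditions: HC≡CMgBr (0.5 M in THF, 6 equiv), THF, 0 °C → rt; inverse quench into 1 M HCl, 0 °C
Reagents that add atoms: ethynylmagnesium bromide C#C[Mg]Br
Why: Weinreb ketone synthesis, in which one equivalent of Grignard reagent removes the pyrrole N–H proton, two more add to the amides to give the chelated adduct 7 that cannot add again, and the cold acidic inverse quench protonates the released N,O-dimethylhydroxylamine before it can add to the terminal ynone.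

Step 4
Reactants: 9 4-hydroxy-2H-pyran-2-one
Product: 10 4-methoxy-2H-pyran-2-one
Conditions: Me2SO4 (1.2 equiv), K2CO3, acetone, reflux
Reagents that add atoms: dimethyl sulfate COS(=O)(=O)OC
Why: Williamson-type O-alkylation of the vinylogous acid with a hard methylating agent should favour the 4-methoxy-2-pyrone over the 2-methoxy-4-pyrone isomer, as it does for the 6-methyl analogue.

Step 5
Reactants: 10 4-methoxy-2H-pyran-2-one
Product: 11 3,5-dibromo-4-methoxy-2H-pyran-2-one
Conditions: Br2 (2.2 equiv), NaOAc (2.2 equiv), AcOH, rt → 50 °C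
Reagents that add atoms: bromine BrBr
Why: Electrophilic bromination at the two nucleophilic positions of the 2-pyrone, C3 (beta-carbon of the C4 enol ether) and C5 (beta-carbon of the ring enol ester), with NaOAc buffering HBr so that the methyl enol ether survives.

Step 6
Reactants: 8 1,1'-[3,4-bis(4-methoxyphenyl)-1H-pyrrole-2,5-diyl]bis(prop-2-yn-1-one); 11 3,5-dibromo-4-methoxy-2H-pyran-2-one (2 molecules react, 4 equiv used)
Product: 13 [3,4-bis(4-methoxyphenyl)-1H-pyrrole-2,5-diyl]bis[(3,5-dibromo-4-methoxyphenyl)methanone], via bis(2-oxabicyclo[2.2.2]octa-5,7-dien-3-one) adduct 12 (not isolated)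
Conditions: 11 (4 equiv), BHT (5 mol %), PhCl (0.1 M), 135 °C, sealed tube
Reagents that add atoms: none
Why: Each terminal ynone adds as dienophile across C3 and C6 of the pyrone diene (C3=C4–C5=C6) in a thermal, concerted but asynchronous [4+2] cycloaddition in which the bond from pyrone C3 to the terminal alkyne CH runs ahead of the bond from pyrone C6 to the acyl-bearing alkyne carbon, and the bridged lactone 12 then loses CO2 by retro-[4+2] to give the arene directly with no oxidation step. The closest known reaction type is the 2-pyrone/alkyne Diels–Alder–decarboxylation route to benzenes, established for halogenated and alkoxylated 2-pyrones with activated alkynes. Each of the two benzene rings is closed by an intermolecular cycloaddition that forms two C–C bonds (aryl C2–C3 and aryl C1–C6), followed by cycloreversion. The bridgehead stereocentres of 12 are transient and vanish on aromatisation, so no stereocontrol is required. The step needs regioselectivity, acyl-bearing carbon to C6 and CH to C3, which puts OMe para to the ketone: the 4-methoxy group makes C3 the enol-ether beta-carbon with the largest HOMO coefficient, the ring oxygen on C6 acts in the same sense, the ynone carries its largest LUMO coefficient on the terminal carbon, and sterics agree because the unsubstituted alkyne terminus meets the brominated C3 while the acyl-bearing carbon meets the unsubstituted C6–H. Excess pyrone, moderate dilution and a radical inhibitor should keep cycloaddition ahead of ynone oligomerisation.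

Step 7
Reactants: 13 [3,4-bis(4-methoxyphenyl)-1H-pyrrole-2,5-diyl]bis[(3,5-dibromo-4-methoxyphenyl)methanone]
Product: 15 [3,4-bis(4-hydroxyphenyl)-1H-pyrrole-2,5-diyl]bis[(3,5-dibromo-4-hydroxyphenyl)methanone], via tetrakis(dibromoboryl) aryl ether 14 (not isolated)
Conditions: BBr3 (10 equiv), CH2Cl2, −78 °C → rt; MeOH then H2O
Reagents that add atoms: boron tribromide BrB(Br)Br (boron and bromine of intermediate 14 only)
Why: Lewis-acid ether cleavage in which BBr3 complexes each methoxy oxygen and bromide removes the methyl group by SN2, also at the methoxy groups flanked by two bromines, while diaryl ketones, aryl bromides and the pyrrole are inert and work-up hydrolyses the B–O bonds of 14.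

Step 8
Reactants: 15 [3,4-bis(4-hydroxyphenyl)-1H-pyrrole-2,5-diyl]bis[(3,5-dibromo-4-hydroxyphenyl)methanone]
Product: 16 [3,4-bis(3,5-dibromo-4-hydroxyphenyl)-1H-pyrrole-2,5-diyl]bis[(3,5-dibromo-4-hydroxyphenyl)methanone] (target)
Conditions: Br2 (4.2 equiv), AcOH, rt
Reagents that add atoms: bromine BrBr
Why: Electrophilic aromatic bromination of phenols, in which only the four positions ortho to the hydroxyl groups on the aryl rings at pyrrole C3 and C4 are free and activated, since the aroyl rings already carry bromine at both ortho positions and the pyrrole is fully substituted and deactivated by two acyl groups.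

**Compound list**

1 | 4-methoxyphenylpyruvic acid [3-(4-methoxyphenyl)-2-oxopropanoic acid] | COc1ccc(CC(=O)C(=O)O)cc1 | starting material
2 | dilithium 3,4-bis(4-methoxyphenyl)-2,5-dioxohexanedioate (meso and racemic forms, both converge) | [Li+].[Li+].[O-]C(=O)C(=O)C(c1ccc(OC)cc1)C(c1ccc(OC)cc1)C(=O)C(=O)[O-] | intermediate (not isolated)
3 | 3,4-bis(4-methoxyphenyl)-1H-pyrrole-2,5-dicarboxylic acid | OC(=O)c1[nH]c(C(=O)O)c(-c2ccc(OC)cc2)c1-c1ccc(OC)cc1 | intermediate
4 | 2,5-bis(imidazol-1-ylcarbonyl)-3,4-bis(4-methoxyphenyl)-1H-pyrrole | O=C(n1ccnc1)c1[nH]c(C(=O)n2ccnc2)c(-c2ccc(OC)cc2)c1-c1ccc(OC)cc1 | intermediate (not isolated)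
5 | N2,N5-dimethoxy-N2,N5-dimethyl-3,4-bis(4-methoxyphenyl)-1H-pyrrole-2,5-dicarboxamide | CON(C)C(=O)c1[nH]c(C(=O)N(C)OC)c(-c2ccc(OC)cc2)c1-c1ccc(OC)cc1 | intermediate
6 | ethynylmagnesium bromide | C#C[Mg]Br | starting material
7 | tris(bromomagnesium) bis(hemiaminal) adduct: N-bromomagnesio pyrrole carrying at C2 and C5 a C(OMgBr)(C≡CH)N(OMe)Me group (mixture of diastereomers) | C#CC(O[Mg]Br)(N(C)OC)c1n([Mg]Br)c(C(O[Mg]Br)(C#C)N(C)OC)c(-c2ccc(OC)cc2)c1-c1ccc(OC)cc1 | intermediate (not isolated)
8 | 1,1'-[3,4-bis(4-methoxyphenyl)-1H-pyrrole-2,5-diyl]bis(prop-2-yn-1-one) | C#CC(=O)c1[nH]c(C(=O)C#C)c(-c2ccc(OC)cc2)c1-c1ccc(OC)cc1 | intermediate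
9 | 4-hydroxy-2H-pyran-2-one | O=C1C=C(O)C=CO1 | starting material
10 | 4-methoxy-2H-pyran-2-one | COC1=CC(=O)OC=C1 | intermediate
11 | 3,5-dibromo-4-methoxy-2H-pyran-2-one | COC1=C(Br)C(=O)OC=C1Br | intermediate
12 | 2,5-bis[(4,7-dibromo-8-methoxy-3-oxo-2-oxabicyclo[2.2.2]octa-5,7-dien-6-yl)carbonyl]-3,4-bis(4-methoxyphenyl)-1H-pyrrole (mixture of diastereomers) | O=C1OC2C(Br)=C(OC)C1(Br)C=C2C(=O)c1[nH]c(C(=O)C2=CC3(Br)C(=O)OC2C(Br)=C3OC)c(-c2ccc(OC)cc2)c1-c1ccc(OC)cc1 | intermediate (not isolated)
13 | [3,4-bis(4-methoxyphenyl)-1H-pyrrole-2,5-diyl]bis[(3,5-dibromo-4-methoxyphenyl)methanone] | O=C(c1cc(Br)c(OC)c(Br)c1)c1[nH]c(C(=O)c2cc(Br)c(OC)c(Br)c2)c(-c2ccc(OC)cc2)c1-c1ccc(OC)cc1 | intermediate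
14 | tetrakis(dibromoboryl) aryl ether of 15 | O=C(c1cc(Br)c(OB(Br)Br)c(Br)c1)c1[nH]c(C(=O)c2cc(Br)c(OB(Br)Br)c(Br)c2)c(-c2ccc(OB(Br)Br)cc2)c1-c1ccc(OB(Br)Br)cc1 | intermediate (not isolated)
15 | [3,4-bis(4-hydroxyphenyl)-1H-pyrrole-2,5-diyl]bis[(3,5-dibromo-4-hydroxyphenyl)methanone] | O=C(c1cc(Br)c(O)c(Br)c1)c1[nH]c(C(=O)c2cc(Br)c(O)c(Br)c2)c(-c2ccc(O)cc2)c1-c1ccc(O)cc1 | intermediate
16 | [3,4-bis(3,5-dibromo-4-hydroxyphenyl)-1H-pyrrole-2,5-diyl]bis[(3,5-dibromo-4-hydroxyphenyl)methanone] | O=C(c1cc(Br)c(O)c(Br)c1)c1[nH]c(C(=O)c2cc(Br)c(O)c(Br)c2)c(-c2cc(Br)c(O)c(Br)c2)c1-c1cc(Br)c(O)c(Br)c1 | target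

**Step count**

Total: 8 steps. Longest linear sequence: 6 steps (1, 2, 3, 6, 7, 8); the pyrone branch (4, 5) joins at step 6.

**Steps most likely to fail**

1. Step 6. The ynone may add to the diene in the reversed orientation, with the acyl-bearing carbon bonding to C3. The lactone carbonyl and the two bromines would bias the diene that way, and only the 4-methoxy group, the ring oxygen and sterics oppose them. A hindered trisubstituted diene may also react so slowly that thermal oligomerisation of the ynone or conjugate addition to it takes over.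
   Fallback, setting out from diacid 3: decarboxylation in 2-aminoethanol at about 170 °C should give 3,4-bis(4-methoxyphenyl)-1H-pyrrole F1. Purchasable 3,5-dibromo-4-methoxybenzoic acid is converted with SOCl2 into 3,5-dibromo-4-methoxybenzoyl chloride F2. Friedel–Crafts acylation of F1 at both free alpha positions with F2 (2.5 equiv) and AlCl3 in 1,2-dichloroethane, rt → 60 °C, should give 13, where the route is rejoined before step 7. Partial loss of methyl groups under AlCl3 would be harmless because step 7 removes them all.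

2. Step 3. The magnesium pyrrolide formed by N–H deprotonation lowers the electrophilicity of both amides, so addition may stop at the mono-ketone. During work-up the released hydroxylamine may add to the terminal ynone.
   Fallback, setting out from diacid 3: SOCl2 (cat. DMF, toluene, 60 °C) should give 3,4-bis(4-methoxyphenyl)-1H-pyrrole-2,5-dicarbonyl dichloride F3. Friedel–Crafts acylation of bis(trimethylsilyl)acetylene with F3 and AlCl3 in CH2Cl2 at 0 °C, with no base present, should give 2,5-bis[3-(trimethylsilyl)propynoyl]-3,4-bis(4-methoxyphenyl)-1H-pyrrole F4. Mild desilylation with dilute aqueous Na2B4O7 in MeOH at rt should give bis-ynone 8, where the route is rejoined before step 6.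

3. Step 5. The second bromination, at C5, may stall after C3 has been substituted, or bromine may add across C5=C6 and open the lactone.
   Fallback, setting out from 10 and 8: the unbrominated pyrone 10 is used in the cycloaddition under the conditions of step 6, which should give 2,5-bis(4-methoxybenzoyl)-3,4-bis(4-methoxyphenyl)-1H-pyrrole F5. BBr3 should give 2,5-bis(4-hydroxybenzoyl)-3,4-bis(4-hydroxyphenyl)-1H-pyrrole F6. Br2 (8.5 equiv) in AcOH should then brominate all eight positions ortho to the four phenols, those of the aroyl rings included, and give the target 16 directly.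

**Further compounds**

F1 | step 6 | 3,4-bis(4-methoxyphenyl)-1H-pyrrole | COc1ccc(cc1)-c1c[nH]cc1-c1ccc(OC)cc1
F2 | step 6 | 3,5-dibromo-4-methoxybenzoyl chloride | COc1c(Br)cc(cc1Br)C(Cl)=O
F3 | step 3 | 3,4-bis(4-methoxyphenyl)-1H-pyrrole-2,5-dicarbonyl dichloride | ClC(=O)c1[nH]c(C(Cl)=O)c(-c2ccc(OC)cc2)c1-c1ccc(OC)cc1
F4 | step 3 | 2,5-bis[3-(trimethylsilyl)propynoyl]-3,4-bis(4-methoxyphenyl)-1H-pyrrole | C[Si](C)(C)C#CC(=O)c1[nH]c(C(=O)C#C[Si](C)(C)C)c(-c2ccc(OC)cc2)c1-c1ccc(OC)cc1
F5 | step 5 | 2,5-bis(4-methoxybenzoyl)-3,4-bis(4-methoxyphenyl)-1H-pyrrole | O=C(c1ccc(OC)cc1)c1[nH]c(C(=O)c2ccc(OC)cc2)c(-c2ccc(OC)cc2)c1-c1ccc(OC)cc1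
F6 | step 5 | 2,5-bis(4-hydroxybenzoyl)-3,4-bis(4-hydroxyphenyl)-1H-pyrrole | O=C(c1ccc(O)cc1)c1[nH]c(C(=O)c2ccc(O)cc2)c(-c2ccc(O)cc2)c1-c1ccc(O)cc1
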